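**Assumption:** the target has no stereocentre or stereoaxis (it is achiral), so "single enantiomer" calls for no stereocontrol.

## Retrosynthetic overview

1. Target 8 ⇒ 6,7-dihydro compound 7 by dehydrogenation of C6–C7 (last operation, no ring formed).
2. 7 ⇒ N-tryptophyl-6-bromooxindole 4 by a new tandem step: oxalyl chloride activates the lactam, installs the C13 ketoester and lets the tethered indole close the central pyrido ring (C12a–C12b).
3. 4 ⇒ amide 3 by the key disconnection, the aryl C–N bond N5–C4a, made by intramolecular Cu-catalysed amide N-arylation.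
4. 3 ⇒ tryptamine 1 + 2-(2,4-dibromophenyl)acetic acid 2 (amide bond).
5. Ring order: indole B and the bromoarene are bought → five-membered N-ring of indole A (C–N) → central pyrido ring (C–C) → aromatisation.

## Route

Step 1
Reactants: 1 tryptamine; 2 2-(2,4-dibromophenyl)acetic acid
Product: 3 N-[2-(1H-indol-3-yl)ethyl]-2-(2,4-dibromophenyl)acetamide
Conditions: 2, CDI (1.1 equiv), THF, rt, 1 h; then 1 (1.0 equiv), rt, 4 h
Reagents that add atoms: none
Why: CDI turns 2 into its acyl imidazolide, which the primary amine of 1 acylates far faster than the indole N–H (amide coupling); no stereocentre is formed.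

Step 2
Reactants: 3 N-[2-(1H-indol-3-yl)ethyl]-2-(2,4-dibromophenyl)acetamide
Product: 4 6-bromo-1-[2-(1H-indol-3-yl)ethyl]-1,3-dihydro-2H-indol-2-one
Conditions: CuI (10 mol%), N,N'-dimethylethylenediamine (20 mol%), K2CO3 (2 equiv), degassed toluene (0.05 M), 100 °C
Reagents that add atoms: none
Why: Goldberg-type (Ullmann) intramolecular amide N-arylation: the Cu(I) amidate can reach only the ortho C–Br through a five-membered ring closure, so the aryl C–N bond (N5–C4a of the target) forms while the para bromide and the indole N–H stay untouched; no stereocentre.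

Step 3
Reactants: 4 6-bromo-1-[2-(1H-indol-3-yl)ethyl]-1,3-dihydro-2H-indol-2-one
Product: 7 methyl 2-(3-bromo-6,7-dihydro-12H-pyrido[1,2-a:3,4-b']diindol-13-yl)-2-oxoacetate, via chloroindolyl glyoxylyl chloride 5 (not isolated), via pentacyclic glyoxylyl chloride 6 (not isolated)
Conditions: (COCl)2 (2.3 equiv), ClCH2CH2Cl (0.05 M), 0 °C → rt, then 70 °C; then MeOH, 0 °C → rt
Reagents that add atoms: oxalyl chloride ClC(=O)C(=O)Cl; methanol CO
Why: Proposed new method: oxalyl chloride acts twice — it deoxychlorinates the lactam (O-acylation, chloride return, loss of CO and CO2) to a 2-chloroindole that is C3-glyoxylated at once to 5, whose C2–Cl is now a vinylogous acid chloride (chloroiminium character under the HCl formed), so the tethered indole C2 closes the six-membered ring by addition–elimination to 6 (ring closure before glyoxylation would converge on the same 6) and MeOH gives ester 7; the closest known reaction types are the Vilsmeier–Haack–Arnold chloroformylation of oxindoles to 2-chloro-3-formylindoles, the Bischler–Napieralski cyclisation of N-tryptophyl lactams and the C3-glyoxylation of indoles with oxalyl chloride; no stereocentre.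

Step 4
Reactants: 7 methyl 2-(3-bromo-6,7-dihydro-12H-pyrido[1,2-a:3,4-b']diindol-13-yl)-2-oxoacetate
Product: 8 methyl 2-(3-bromo-12H-pyrido[1,2-a:3,4-b']diindol-13-yl)-2-oxoacetate
Conditions: DDQ (1.2 equiv), 1,4-dioxane, 80 °C, Ar
Reagents that add atoms: none
Why: DDQ dehydrogenation: hydride abstraction from C7 gives an indol-3-ylmethyl cation stabilised by N12, loss of the C6 proton aromatises the pyrido ring, and the C13 ketoester shields the otherwise oxidation-prone indole C3 (same reaction type as the DDQ aromatisation of 5,6-dihydropyrrolo[2,1-a]isoquinolines); the product is achiral.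

## Compound list

1 | tryptamine [2-(1H-indol-3-yl)ethan-1-amine] | NCCc1c[nH]c2ccccc12 | starting material
2 | 2-(2,4-dibromophenyl)acetic acid | OC(=O)Cc1ccc(Br)cc1Br | starting material
3 | N-[2-(1H-indol-3-yl)ethyl]-2-(2,4-dibromophenyl)acetamide | O=C(Cc1ccc(Br)cc1Br)NCCc1c[nH]c2ccccc12 | intermediate
4 | 6-bromo-1-[2-(1H-indol-3-yl)ethyl]-1,3-dihydro-2H-indol-2-one | O=C1Cc2ccc(Br)cc2N1CCc1c[nH]c2ccccc12 | intermediate
5 | 2-{6-bromo-2-chloro-1-[2-(1H-indol-3-yl)ethyl]-1H-indol-3-yl}-2-oxoacetyl chloride (not isolated) | O=C(Cl)C(=O)c1c(Cl)n(CCc2c[nH]c3ccccc23)c2cc(Br)ccc12 | intermediate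
6 | 2-(3-bromo-6,7-dihydro-12H-pyrido[1,2-a:3,4-b']diindol-13-yl)-2-oxoacetyl chloride (not isolated) | O=C(Cl)C(=O)c1c2ccc(Br)cc2n2CCc3c4ccccc4[nH]c3-c12 | intermediate
7 | methyl 2-(3-bromo-6,7-dihydro-12H-pyrido[1,2-a:3,4-b']diindol-13-yl)-2-oxoacetate | COC(=O)C(=O)c1c2ccc(Br)cc2n2CCc3c4ccccc4[nH]c3-c12 | intermediate
8 | methyl 2-(3-bromo-12H-pyrido[1,2-a:3,4-b']diindol-13-yl)-2-oxoacetate (achiral) | COC(=O)C(=O)c1c2ccc(Br)cc2n2ccc3c4ccccc4[nH]c3c12 | target

## Step count and risks

Total step count: 4. Longest linear sequence: 4.

**Steps most likely to fail**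

Step 3 (the proposed new step). The risks are glyoxylation of the tryptophyl indole at its free C2 before the lactam is consumed, O,C-bis-acylation of the lactam enol, or sluggish ring closure of 5. The fallback uses known chemistry and separates the two roles of the reagent. It sets out from 4: POCl3 in refluxing toluene effects the classical Bischler–Napieralski-type closure of an N-tryptophyl lactam and gives 3-bromo-6,7-dihydro-12H-pyrido[1,2-a:3,4-b']diindole F1. Ordinary indole C3-glyoxylation of this compound [(COCl)2, CH2Cl2, 0 °C; then MeOH] comes back to the route at 7.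

Step 2. The risks are intermolecular N-arylation (indole N–H or the para bromide) and copper/air oxidation of the oxindole CH2 to an isatin. The fallback reverses the order in which the two C–N bonds are made. It sets out from 2 (with 1): carboxylate-assisted Ullmann amination of the potassium salt of 2 at the bromide ortho to the CH2CO2– arm (CuI, L-proline, K2CO3, DMSO, 70 °C) gives 2-{4-bromo-2-[2-(1H-indol-3-yl)ethylamino]phenyl}acetic acid F2. This lactamises on acidification (AcOH, 60 °C) and comes back to the route at 4.

Step 4. The risks are incomplete hydride abstraction from the acceptor-substituted biindole and DDQ adducts at N12. The fallback replaces hydride abstraction by ionic halogenation and dehydrohalogenation. It sets out from 7: t-BuOCl/Et3N (CH2Cl2, –78 °C) chlorinates C3 of the 2,3-disubstituted indole and gives racemic methyl 2-(3-bromo-7a-chloro-6,7-dihydro-7aH-pyrido[1,2-a:3,4-b']diindol-13-yl)-2-oxoacetate F3. DBU at rt then eliminates HCl across C7–C7a, and tautomerisation of the alkylidene-indolenine comes back to the route at 8.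

Further compounds
F1 | step 3 | 3-bromo-6,7-dihydro-12H-pyrido[1,2-a:3,4-b']diindole | Brc1ccc2cc3-c4[nH]c5ccccc5c4CCn3c2c1
F2 | step 2 | 2-{4-bromo-2-[2-(1H-indol-3-yl)ethylamino]phenyl}acetic acid | OC(=O)Cc1ccc(Br)cc1NCCc1c[nH]c2ccccc12
F3 | step 4 | methyl 2-(3-bromo-7a-chloro-6,7-dihydro-7aH-pyrido[1,2-a:3,4-b']diindol-13-yl)-2-oxoacetate (racemic at C7a) | COC(=O)C(=O)c1c2ccc(Br)cc2n2CCC3(Cl)c4ccccc4N=C3c12
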